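## Analysis of the target

Numbering used for the target: chromene locants for the core (O1, C2, C3, C4, C4a, C5–C8, C8a); C1′–C4′ for the cyclobutane (C1′ carries the CH2 link to C8, C2′ is CMe2, C3′ carries the isopropenyl group, C4′ is CH2); C1″–C3″ for the prenyl group on C8; hexanoic acid locants for the chain on C6.

The core is a dearomatised acylphloroglucinol. The carbocycle C4a–C8a holds the C5–OH/C7=O enol–ketone pair and the C8a–O1 enol ether, and is fused to a 2,3-dimethyl-2,3-dihydropyran-4-one (O1–C4). The six stereocentres fall into four groups that cannot control each other: the cis pair C2 (R)/C3 (S); C3 (S) of the hexanoic acid on C6; the all-carbon quaternary C8 (R); and the cis pair C1′ (S)/C3′ (R). The ring C1′–C4′, with a one-carbon arm on C1′, a gem-dimethyl carbon and a cis isopropenyl arm on C3′, is the four-membered ring of a pinane: in verbenone only C3 has to be excised to reach it. C8 is the crux: it is flanked by two near-equivalent sp2 carbons (C7=O, C8a–O1), and the nearest stereocentre (C1′) lies across a freely rotating CH2, so neither neighbours nor thermodynamics can set it. Its environment O=C7–C8–C1″H2–C2″H=C3″ is a γ,δ-unsaturated ketone, the retron of a Claisen rearrangement. Sensitive points: C3–H next to C4=O (cis to trans epimerisation and retro-oxa-Michael opening under base); the acidic, oxidisable, O/C-ambident enolised triketone; the prenyl group beside an enol OH (acid-induced chroman formation); and the acid-labile isopropenyl group on a strained ring. The synthesis is hard because a hexasubstituted ring with three different carbon substituents and three differentiated oxygens must be assembled regiochemically, and the isolated C8 centre must be fixed absolutely.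

## Retrosynthetic reasoning

**21 to 20.** The C5 enol oxygen and the carboxylic acid are tied back as an enol lactone. This lactone is the dihydrocoumarin that differentiates the three phloroglucinol oxygens throughout the route, so the acid needs no other protecting group. The forward step is a cold hydroxide opening of an activated enol ester.

**20 to 19.** The C2″=C3″ bond is cut in the metathesis sense: the isopropylidene terminus is replaced by an ethylidene terminus. A prenyl group cannot be delivered with chirality transfer (the ether carbon would carry two methyls), whereas a but-2-enyl group can. One cross-metathesis is the price for control of C8.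

**19 to 18 (key disconnection).** The C8–C1″ bond is cut and the far allyl carbon is reconnected to the oxygen on C7, which re-aromatises the ring. The quaternary centre is exchanged for a secondary allylic C–O stereocentre in a flat aryl ether. The forward [3,3] shift has to choose C8 over the other ortho carbon, pass through a chair with equatorial methyl, and stop at the blocked dienone.

**18 to 16 and 17.** The aryl–O–CH bond is cut. Etherification with inversion of a purchasable allylic alcohol sets the configuration that will be relayed to C8.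

**16 to 14 and 5 (through 15).** The C8–CH2 bond is cut with the arene as electrophile and the cyclobutylmethyl unit as nucleophile. The opposite polarity (phenol plus an unactivated β-branched alkyl halide) would give O-alkylation. No carbonyl is ever placed next to C1′ or C3′, so the cis ring cannot leak.

**5 back to 1.** Functional group changes lead from the iodide through alcohol 4 and acid 3 to keto acid 2, and oxidative excision of C3 of 1 gives 2. C2 of 1 becomes the CH2 link, C4 and its methyl become the isopropenyl group, and both ring stereocentres are bought.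

**14 to 13 to 11 (through 12), then 10 and 7.** The iodine is removed; the pyranone is opened at the aryl–C4 ketone bond (intramolecular Friedel–Crafts acylation forward) and then at O1–C2 (etherification with inversion forward). The cis C2/C3 pair is thereby reduced to the anti hydroxy ester 7, which is one alkylation from the chiral-pool ester 6.

**10 to 9 to 8.** The phenols are masked as methyl ethers and the C4–propyl bond of the lactone is cut. The forward step is a catalytic asymmetric conjugate addition of a propyl nucleophile to a flat coumarin and sets the side-chain centre.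

## Alternatives that were turned down

Alternative 1: the textbook, biomimetic cut of C8–C1″ by alkylative dearomatisation. The forward step treats the fully aromatic acid (3S)-3-[(2R,3S)-8-{[(1S,3R)-2,2-dimethyl-3-(prop-1-en-2-yl)cyclobutyl]methyl}-5,7-dihydroxy-2,3-dimethyl-4-oxochroman-6-yl]hexanoic acid A1 with a prenyl electrophile and base. It was turned down for four reasons:
- Both faces of the planar phenoxide are equivalent to an external electrophile, so C8 would form as a mixture.
- C6, also alkyl-substituted and flanked by two phenoxide oxygens, competes with C8.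
- O-prenylation competes with C-prenylation.
- The basic medium endangers the cis C2/C3 pair.

A chiral palladium catalyst can address the first point, but it must recognise a remote difference between C7–O and C8a–O. It is kept only as a fallback.

Alternative 2: cut C1′–C4′ and C2′–C3′, that is, build the cyclobutane last by [2+2] cycloaddition. The precursor is the 8,8-diprenyl compound (3S)-3-[(2R,3S)-5-hydroxy-2,3-dimethyl-8,8-bis(3-methylbut-2-en-1-yl)-4,7-dioxo-3,4,7,8-tetrahydro-2H-chromen-6-yl]hexanoic acid A2, in which C8 is not yet stereogenic; it would react with the C5 1,3-diene at its monosubstituted double bond. One step would create C8, C1′ and C3′, and the precursor is much simpler. It was turned down for these reasons: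
- Nothing distinguishes the two prenyl groups, the alkene faces, or cis from trans.
- Radical-cation cycloadditions of dienes drain into cyclohexenes.
- The enolised triketone is oxidised or excited before an isolated trisubstituted alkene is.

Alternative 3: cut C8–CH2 last, reversing the order of the two C8 substituents. The 8-prenyl phenol (3S)-3-[(2R,3S)-5,7-dihydroxy-2,3-dimethyl-8-(3-methylbut-2-en-1-yl)-4-oxochroman-6-yl]hexanoic acid A3 would be dearomatised by iodide 5 or by the corresponding primary radical. It was turned down for these reasons: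
- An unactivated, β-branched primary iodide O-alkylates a phloroglucinol and needs base and heat.
- The cyclobutylmethyl radical can open towards the tertiary radical by C1′–C2′ cleavage.
- The group is not allylic, so no sigmatropic or π-allyl device can carry stereochemical information to C8.

Key step: step 13

Remarks on the chemistry:
- Compounds 1, 6, 8 and 17 are taken as purchasable.
- The 5-hydroxy-7-oxo and 7-hydroxy-5-oxo forms of 21 are tautomers, so carrying the C5 oxygen as the lactone oxygen loses nothing.
- Compounds 13–20 carry pyrano[2,3-f]chromene locants. These map onto the target as: C4 = side-chain C3; C4a = C6; C5 = C7; C6 = C8; C6a = C8a; O7 = O1; C8 = C2; C9 = C3; C10 = C4; C10a = C4a; C10b = C5.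

## Steps

Step 1
Reactants: 1 (1R,5R)-(+)-verbenone
Product: 2 (1R,3S)-3-acetyl-2,2-dimethylcyclobutane-1-carboxylic acid (cis-pinononic acid)
Conditions: RuCl3·xH2O (2 mol%), NaIO4 (4.2 equiv), CCl4/MeCN/H2O, rt
Reagents that add atoms: sodium periodate [Na+].[O-]I(=O)(=O)=O; water O
Why: RuO4 formed in situ cleaves the only C=C (C3=C4), and the resulting α-keto acid loses C3 as CO2 (oxidative alkene cleavage). The two ring stereocentres are not touched and are cis by the constraint of the bicycle.

Step 2
Reactants: 2 (1R,3S)-3-acetyl-2,2-dimethylcyclobutane-1-carboxylic acid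
Product: 3 (1R,3R)-2,2-dimethyl-3-(prop-1-en-2-yl)cyclobutane-1-carboxylic acid
Conditions: Ph3PCH3Br (2.6 equiv), KN(SiMe3)2 (2.5 equiv), THF, 0 °C; add 2 at −78 °C → rt; aq. citric acid
Reagents that add atoms: methyltriphenylphosphonium bromide C[P+](c1ccccc1)(c1ccccc1)c1ccccc1.[Br-]
Why: Wittig methylenation of the methyl ketone. The carboxylate formed by the first equivalent of ylide protects C1 from enolisation, and cold addition to a pre-formed ylide limits epimerisation next to the ketone.

Step 3
Reactants: 3 (1R,3R)-2,2-dimethyl-3-(prop-1-en-2-yl)cyclobutane-1-carboxylic acid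
Product: 4 [(1R,3R)-2,2-dimethyl-3-(prop-1-en-2-yl)cyclobutyl]methanol
Conditions: LiAlH4 (1.5 equiv), Et2O, 0 °C → rt; H2O work-up
Reagents that add atoms: none
Why: Hydride reduction of the acid to the primary alcohol; the 1,1-disubstituted alkene and both stereocentres are inert.

Step 4
Reactants: 4 [(1R,3R)-2,2-dimethyl-3-(prop-1-en-2-yl)cyclobutyl]methanol
Product: 5 (1R,3R)-1-(iodomethyl)-2,2-dimethyl-3-(prop-1-en-2-yl)cyclobutane
Conditions: PPh3, imidazole, I2, CH2Cl2, 0 °C, dark
Reagents that add atoms: iodine II
Why: Appel iodination of a primary alcohol by SN2 at CH2; no cyclobutylcarbinyl cation is formed, so the ring cannot expand.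

Step 5
Reactants: 6 tert-butyl (3S)-3-hydroxybutanoate
Product: 7 tert-butyl (2S,3S)-3-hydroxy-2-methylbutanoate
Conditions: LiN(iPr)2 (2.2 equiv), THF, −78 → −20 °C; MeI (1.3 equiv), THF/DMPU, −78 → −10 °C
Reagents that add atoms: iodomethane CI
Why: Fráter–Seebach alkylation. The chelated lithium alkoxide–enolate is methylated on the face away from the C3 methyl, which should give the 2,3-anti (2S,3S) ester.

Step 6
Reactants: 8 5,7-dimethoxycoumarin
Product: 9 (4S)-5,7-dimethoxy-4-propylchroman-2-one
Conditions: CuBr·SMe2 (5 mol%), 1-[2-(dicyclohexylphosphino)ferrocenyl]ethyldiphenylphosphine (reversed Josiphos, C36H44FeP2, 6 mol%), n-PrMgBr (1.5 equiv), tBuOMe/CH2Cl2, −72 °C; NH4Cl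
Reagents that add atoms: n-propylmagnesium bromide CCC[Mg]Br
Why: Copper-catalysed asymmetric conjugate addition of a Grignard reagent to a coumarin, in which the ferrocenyl diphosphine complex of monovalent copper selects the face of C4. The ligand antipode used is the one that gives 4S; both mirror-image forms are equally available.

Step 7
Reactants: 9 (4S)-5,7-dimethoxy-4-propylchroman-2-one
Product: 10 (4S)-5,7-dihydroxy-4-propylchroman-2-one
Conditions: BBr3 (5 equiv), CH2Cl2, −78 °C → rt; H2O
Reagents that add atoms: none
Why: Lewis-acid cleavage of both aryl methyl ethers. C4 is not involved, and any lactone opened by the reagent recloses on acidic work-up.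

Step 8
Reactants: 10 (4S)-5,7-dihydroxy-4-propylchroman-2-one; 7 tert-butyl (2S,3S)-3-hydroxy-2-methylbutanoate
Product: 11 tert-butyl (2S,3R)-3-{[(4S)-5-hydroxy-2-oxo-4-propylchroman-7-yl]oxy}-2-methylbutanoate
Conditions: PPh3 (1.2 equiv), DIAD (1.2 equiv), 7 (1.05 equiv), THF, 0 °C → rt
Reagents that add atoms: none
Why: Mitsunobu etherification with SN2 inversion at the carbinol carbon (3S to 3R), which sets the future C2 of the pyranone. The 7-OH should react because the 5-OH is peri-hindered by the C4 substituent, and the lactone equivalence of O1 and O5 makes the 7-oxygen unique.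

Step 9
Reactants: 11 tert-butyl (2S,3R)-3-{[(4S)-5-hydroxy-2-oxo-4-propylchroman-7-yl]oxy}-2-methylbutanoate
Product: 13 (4S,8R,9S)-5-hydroxy-8,9-dimethyl-4-propyl-3,4,8,9-tetrahydro-2H,10H-pyrano[2,3-f]chromene-2,10-dione, via free aryloxy acid 12 (not isolated)
Conditions: TFA/CH2Cl2 (1:3), 0 °C → rt, evaporate; then P2O5/MeSO3H (1:10 w/w), 0 °C → rt; ice
Reagents that add atoms: none
Why: Acidolysis of the tert-butyl ester, then intramolecular Friedel–Crafts acylation. Closure should occur para to the free 5-OH, the strongest donor, which is also the position 5,7-dioxygenated 4-alkylcoumarins favour; the ether and α-carbon stereocentres are carried over unchanged, giving the cis (8R,9S) pyranone.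

Step 10
Reactants: 13 (4S,8R,9S)-5-hydroxy-8,9-dimethyl-4-propyl-3,4,8,9-tetrahydro-2H,10H-pyrano[2,3-f]chromene-2,10-dione
Product: 14 (4S,8R,9S)-5-hydroxy-6-iodo-8,9-dimethyl-4-propyl-3,4,8,9-tetrahydro-2H,10H-pyrano[2,3-f]chromene-2,10-dione
Conditions: NIS (1.05 equiv), TFA (10 mol%), MeCN, 0 °C, dark
Reagents that add atoms: N-iodosuccinimide O=C1CCC(=O)N1I
Why: Electrophilic aromatic iodination at the only remaining ring C–H, which lies ortho to the free phenol.

Step 11
Reactants: 14 (4S,8R,9S)-5-hydroxy-6-iodo-8,9-dimethyl-4-propyl-3,4,8,9-tetrahydro-2H,10H-pyrano[2,3-f]chromene-2,10-dione; 5 (1R,3R)-1-(iodomethyl)-2,2-dimethyl-3-(prop-1-en-2-yl)cyclobutane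
Product: 16 (4S,8R,9S)-6-{[(1S,3R)-2,2-dimethyl-3-(prop-1-en-2-yl)cyclobutyl]methyl}-5-hydroxy-8,9-dimethyl-4-propyl-3,4,8,9-tetrahydro-2H,10H-pyrano[2,3-f]chromene-2,10-dione, via alkylzinc iodide 15 (not isolated)
Conditions: 5, Zn dust, LiCl, THF, 45 °C; then 14, Pd(OAc)2 (3 mol%), SPhos (6 mol%), THF/NMP, 25–45 °C, slow addition of 15 (1.6 equiv); aq. NH4Cl
Reagents that add atoms: none
Why: Zinc insertion into the primary iodide, then Negishi sp3–sp2 coupling. Ketone, lactone and unprotected phenol are tolerated because transmetalation outpaces protonolysis of the alkylzinc; the cyclobutane centres have no adjacent carbonyl and keep their configuration (the 1S descriptor only reflects changed priorities).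

Step 12
Reactants: 16 (4S,8R,9S)-6-{[(1S,3R)-2,2-dimethyl-3-(prop-1-en-2-yl)cyclobutyl]methyl}-5-hydroxy-8,9-dimethyl-4-propyl-3,4,8,9-tetrahydro-2H,10H-pyrano[2,3-f]chromene-2,10-dione; 17 (2S)-but-3-en-2-ol
Product: 18 (4S,8R,9S)-5-{[(2R)-but-3-en-2-yl]oxy}-6-{[(1S,3R)-2,2-dimethyl-3-(prop-1-en-2-yl)cyclobutyl]methyl}-8,9-dimethyl-4-propyl-3,4,8,9-tetrahydro-2H,10H-pyrano[2,3-f]chromene-2,10-dione
Conditions: 17 (1.5 equiv), PPh3 (1.6 equiv), DIAD (1.6 equiv), PhMe, 0 °C → rt
Reagents that add atoms: none
Why: Mitsunobu etherification of an acidic phenol (para to the aryl ketone) with SN2 inversion, turning the (S)-alcohol into the (R)-ether. The ether is used without heating so that it does not rearrange before purification.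

Step 13
Reactants: 18 (4S,8R,9S)-5-{[(2R)-but-3-en-2-yl]oxy}-6-{[(1S,3R)-2,2-dimethyl-3-(prop-1-en-2-yl)cyclobutyl]methyl}-8,9-dimethyl-4-propyl-3,4,8,9-tetrahydro-2H,10H-pyrano[2,3-f]chromene-2,10-dione
Product: 19 (4S,6R,8R,9S)-6-[(2E)-but-2-en-1-yl]-6-{[(1S,3R)-2,2-dimethyl-3-(prop-1-en-2-yl)cyclobutyl]methyl}-8,9-dimethyl-4-propyl-3,4,8,9-tetrahydro-2H-pyrano[2,3-f]chromene-2,5,10(6H)-trione
Conditions: PhMe (0.02 M), Ar, 95 °C
Reagents that add atoms: none
Why: This is a thermal aromatic Claisen rearrangement ([3,3] shift) of a di-ortho-substituted aryl secondary-allyl ether; because C6 already carries the cyclobutylmethyl group, the dienone cannot tautomerise and should be kept as a cyclohexa-2,4-dienone stabilised by its vinylogous ester, with the low aromatic stabilisation of an acylphloroglucinol and relief of di-ortho crowding driving the shift. The closest known reaction type is the Claisen rearrangement of optically active aryl 1-methylallyl ethers with 1,3-chirality transfer, together with its dearomatising variant on ortho-blocked phenols and naphthols. No ring is closed; the six-membered transition state is the only cyclic array. The new C6 stereocentre (C8 of the target) is controlled by the (R)-configured C–O carbon: in the chair transition state its methyl is pseudo-equatorial, because the pseudo-axial position runs into the lactone-fused ring carbon, and this places the allyl unit on the face of C6 that gives 6R and the E-alkene. The pseudo-axial propyl group at C4, peri to the ether oxygen, occupies the opposite face, so substrate bias and chirality transfer are matched. Three selectivities are needed: C6 over the other ortho carbon C4a, expected because C4a is a ring-fusion carbon bearing a branched sp3 centre; [3,3] over ionisation, favoured by a non-polar acid-free medium; and no second shift to C10a, which would break the O7–C6a=C10a–C10=O vinylogous ester and build a quaternary centre at a ring fusion.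

Step 14
Reactants: 19 (4S,6R,8R,9S)-6-[(2E)-but-2-en-1-yl]-6-{[(1S,3R)-2,2-dimethyl-3-(prop-1-en-2-yl)cyclobutyl]methyl}-8,9-dimethyl-4-propyl-3,4,8,9-tetrahydro-2H-pyrano[2,3-f]chromene-2,5,10(6H)-trione
Product: 20 (4S,6R,8R,9S)-6-{[(1S,3R)-2,2-dimethyl-3-(prop-1-en-2-yl)cyclobutyl]methyl}-8,9-dimethyl-6-(3-methylbut-2-en-1-yl)-4-propyl-3,4,8,9-tetrahydro-2H-pyrano[2,3-f]chromene-2,5,10(6H)-trione
Conditions: 2-methylbut-2-ene/CH2Cl2 (1:1), RuCl2(H2IMes)(=CH–C6H4-2-OiPr) (second-generation Hoveyda–Grubbs catalyst, 5 mol%), 40 °C, sealed tube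
Reagents that add atoms: 2-methylbut-2-ene CC=C(C)C
Why: Olefin cross-metathesis exchanges the ethylidene terminus of the butenyl group for isopropylidene. The isopropenyl group, 1,1-disubstituted and next to a quaternary carbon, should not react, and C6 is untouched.

Step 15
Reactants: 20 (4S,6R,8R,9S)-6-{[(1S,3R)-2,2-dimethyl-3-(prop-1-en-2-yl)cyclobutyl]methyl}-8,9-dimethyl-6-(3-methylbut-2-en-1-yl)-4-propyl-3,4,8,9-tetrahydro-2H-pyrano[2,3-f]chromene-2,5,10(6H)-trione
Product: 21 (3S)-3-[(2R,3S,8R)-8-{[(1S,3R)-2,2-dimethyl-3-(prop-1-en-2-yl)cyclobutyl]methyl}-5-hydroxy-2,3-dimethyl-8-(3-methylbut-2-en-1-yl)-4,7-dioxo-3,4,7,8-tetrahydro-2H-chromen-6-yl]hexanoic acid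
Conditions: LiOH (2.5 equiv), THF/H2O (3:1), 0 °C; then 1 M HCl to pH 3
Reagents that add atoms: water O
Why: Saponification of an activated enol lactone (a β-acyloxy enone) releases the acid and the C5 enol. Once opened, the triketone is deprotonated first, which shields C3–H from the base; the cold, brief acidification avoids chroman formation with the prenyl group.

## Compound list

1 | (1R,5R)-(+)-verbenone | CC(=CC1=O)[C@H]2C[C@@H]1C2(C)C | starting material
2 | (1R,3S)-3-acetyl-2,2-dimethylcyclobutane-1-carboxylic acid | CC(=O)[C@H]1C[C@@H](C(=O)O)C1(C)C | intermediate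
3 | (1R,3R)-2,2-dimethyl-3-(prop-1-en-2-yl)cyclobutane-1-carboxylic acid | C=C(C)[C@H]1C[C@@H](C(=O)O)C1(C)C | intermediate
4 | [(1R,3R)-2,2-dimethyl-3-(prop-1-en-2-yl)cyclobutyl]methanol | C=C(C)[C@H]1C[C@@H](CO)C1(C)C | intermediate
5 | (1R,3R)-1-(iodomethyl)-2,2-dimethyl-3-(prop-1-en-2-yl)cyclobutane | C=C(C)[C@H]1C[C@@H](CI)C1(C)C | intermediate
6 | tert-butyl (3S)-3-hydroxybutanoate | C[C@H](O)CC(=O)OC(C)(C)C | starting material
7 | tert-butyl (2S,3S)-3-hydroxy-2-methylbutanoate | C[C@H](O)[C@H](C)C(=O)OC(C)(C)C | intermediate
8 | 5,7-dimethoxycoumarin | COc1cc(OC)c2ccc(=O)oc2c1 | starting material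
9 | (4S)-5,7-dimethoxy-4-propylchroman-2-one | CCC[C@H]1CC(=O)Oc2cc(OC)cc(OC)c21 | intermediate
10 | (4S)-5,7-dihydroxy-4-propylchroman-2-one | CCC[C@H]1CC(=O)Oc2cc(O)cc(O)c21 | intermediate
11 | tert-butyl (2S,3R)-3-{[(4S)-5-hydroxy-2-oxo-4-propylchroman-7-yl]oxy}-2-methylbutanoate | C[C@@H](Oc1cc(O)c2c(c1)OC(=O)C[C@@H]2CCC)[C@H](C)C(=O)OC(C)(C)C | intermediate
12 | (2S,3R)-3-{[(4S)-5-hydroxy-2-oxo-4-propylchroman-7-yl]oxy}-2-methylbutanoic acid | C[C@@H](Oc1cc(O)c2c(c1)OC(=O)C[C@@H]2CCC)[C@H](C)C(=O)O | intermediate
13 | (4S,8R,9S)-5-hydroxy-8,9-dimethyl-4-propyl-3,4,8,9-tetrahydro-2H,10H-pyrano[2,3-f]chromene-2,10-dione | CCC[C@H]1CC(=O)Oc2c1c(O)cc4O[C@H](C)[C@H](C)C(=O)c24 | intermediate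
14 | (4S,8R,9S)-5-hydroxy-6-iodo-8,9-dimethyl-4-propyl-3,4,8,9-tetrahydro-2H,10H-pyrano[2,3-f]chromene-2,10-dione | CCC[C@H]1CC(=O)Oc2c1c(O)c(I)c4O[C@H](C)[C@H](C)C(=O)c24 | intermediate
15 | {[(1R,3R)-2,2-dimethyl-3-(prop-1-en-2-yl)cyclobutyl]methyl}zinc iodide | C=C(C)[C@H]1C[C@@H](C[Zn]I)C1(C)C | intermediate
16 | (4S,8R,9S)-6-{[(1S,3R)-2,2-dimethyl-3-(prop-1-en-2-yl)cyclobutyl]methyl}-5-hydroxy-8,9-dimethyl-4-propyl-3,4,8,9-tetrahydro-2H,10H-pyrano[2,3-f]chromene-2,10-dione | CCC[C@H]1CC(=O)Oc2c1c(O)c(C[C@@H]3C[C@H](C(C)=C)C3(C)C)c4O[C@H](C)[C@H](C)C(=O)c24 | intermediate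
17 | (2S)-but-3-en-2-ol | C[C@H](O)C=C | starting material
18 | (4S,8R,9S)-5-{[(2R)-but-3-en-2-yl]oxy}-6-{[(1S,3R)-2,2-dimethyl-3-(prop-1-en-2-yl)cyclobutyl]methyl}-8,9-dimethyl-4-propyl-3,4,8,9-tetrahydro-2H,10H-pyrano[2,3-f]chromene-2,10-dione | CCC[C@H]1CC(=O)Oc2c1c(O[C@H](C)C=C)c(C[C@@H]3C[C@H](C(C)=C)C3(C)C)c4O[C@H](C)[C@H](C)C(=O)c24 | intermediate
19 | (4S,6R,8R,9S)-6-[(2E)-but-2-en-1-yl]-6-{[(1S,3R)-2,2-dimethyl-3-(prop-1-en-2-yl)cyclobutyl]methyl}-8,9-dimethyl-4-propyl-3,4,8,9-tetrahydro-2H-pyrano[2,3-f]chromene-2,5,10(6H)-trione | C=C(C)[C@H]1C[C@@H](C[C@@]2(C/C=C/C)C(=O)C3=C(OC(=O)C[C@@H]3CCC)C4=C2O[C@H](C)[C@H](C)C4=O)C1(C)C | intermediate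
20 | (4S,6R,8R,9S)-6-{[(1S,3R)-2,2-dimethyl-3-(prop-1-en-2-yl)cyclobutyl]methyl}-8,9-dimethyl-6-(3-methylbut-2-en-1-yl)-4-propyl-3,4,8,9-tetrahydro-2H-pyrano[2,3-f]chromene-2,5,10(6H)-trione | C=C(C)[C@H]1C[C@@H](C[C@@]2(CC=C(C)C)C(=O)C3=C(OC(=O)C[C@@H]3CCC)C4=C2O[C@H](C)[C@H](C)C4=O)C1(C)C | intermediate
21 | (3S)-3-[(2R,3S,8R)-8-{[(1S,3R)-2,2-dimethyl-3-(prop-1-en-2-yl)cyclobutyl]methyl}-5-hydroxy-2,3-dimethyl-8-(3-methylbut-2-en-1-yl)-4,7-dioxo-3,4,7,8-tetrahydro-2H-chromen-6-yl]hexanoic acid | C=C(C)[C@H]1C[C@@H](C[C@@]2(CC=C(C)C)C(=O)C([C@@H](CCC)CC(=O)O)=C(O)C3=C2O[C@H](C)[C@H](C)C3=O)C1(C)C | target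

## Step count and risk

Total: 15 steps. Longest linear sequence: 10 steps (8 to 21, steps 6–15). The cyclobutane branch (1 to 5) takes 4 steps and the ester branch (6 to 7) takes 1.

**Step 13 (key step).** Three things are most likely to go wrong:
- Leakage of the allyl group to the other ortho carbon C4a, or onward by a second [3,3] shift.
- Erosion of chirality transfer through a boat transition state or through ionisation to an ion pair.
- Incomplete conversion if the ether–dienone equilibrium is less one-sided than expected for this weakly aromatic ring.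

Fallback: from 16, omit 18 and 19. Treat 16 with tert-butyl 3-methylbut-2-en-1-yl carbonate, Pd2(dba)3 (2.5 mol%) and the bis(2-diphenylphosphinobenzamide) of (R,R)- or (S,S)-cyclohexane-1,2-diamine in CH2Cl2 at 0 °C to rt. Zerovalent palladium ionises the carbonate, the liberated tert-butoxide deprotonates the phenol, and the π-prenyl complex of divalent palladium is attacked by C6 at its unsubstituted terminus. Any O-prenyl ether re-ionises, and the ligand antipode is chosen to reinforce the facial bias of the C4 propyl group. This allylic alkylation with dearomatisation returns to the route at 20 and makes no compound outside the list (entry F0).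

**Step 12.** The phenol is flanked on both sides and the alcohol is secondary and allylic. Slow etherification, SN2′ attack giving the achiral but-2-enyl ether, and elimination to butadiene are the likely failures. Fallback: from 16, run the Mitsunobu reaction with (2S)-but-3-yn-2-ol, which is slimmer and has no SN2′ channel, to give the aryl (2R)-but-3-yn-2-yl ether F1. Semi-hydrogenate it (H2, Pd/CaCO3 poisoned with Pb(OAc)2, quinoline, EtOAc), to which the hindered isopropenyl group should be inert; this returns to the route at 18.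

**Step 9.** Acylation at the ring carbon ortho rather than para to the free phenol would give the regioisomeric, chelated pyranone. Strong acid could also move the lactone between the two oxygens by opening and reclosure, or erode the cis C8/C9 relationship by enolisation. Fallback: from 11, silylate the 5-OH (iPr3SiOTf, 2,6-lutidine) to give the triisopropylsilyl ether F2, which blocks the ortho carbon sterically and activates the para carbon. Cyclise under the milder TFA then (CF3CO)2O conditions to the silylated tricycle F3, and remove the silyl group with Bu4NF/AcOH, returning to the route at 13.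

**Step 6.** The peri methoxy group and the electron-rich ring may slow conjugate addition enough for 1,2-attack on the lactone or an uncatalysed racemic pathway to compete. Fallback: from 8, use a rhodium-catalysed asymmetric 1,4-addition of (E)-prop-1-enylboronic acid (Rh(acac)(C2H4)2, (R)- or (S)-SEGPHOS, dioxane/H2O, 60 °C), a reaction type established for coumarins, to give (4R)-5,7-dimethoxy-4-[(1E)-prop-1-en-1-yl]chroman-2-one F4. Hydrogenation (H2, Pd/C) returns to the route at 9; the descriptor changes only because the priorities change.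

**Step 8.** β-Elimination of the activated β-hydroxy ester to the tiglate, and loss of selectivity between the two phenols (or double etherification), are the likely failures. Fallback: from 7, cleave the ester (TFA) to (2S,3S)-3-hydroxy-2-methylbutanoic acid F5 and close it with retention (PhSO2Cl, pyridine, 0 °C) to (3S,4S)-3,4-dimethyloxetan-2-one F6. Open F6 with the mono-phenoxide of 10 (K2CO3, 1 equiv, MeCN) by SN2 attack at the O-bearing carbon with inversion. This gives the aryloxy acid directly and returns to the route at 12, which then enters the second half of step 9.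

## Further compounds

F0 | step 13 | none | none
F1 | step 12 | (4S,8R,9S)-5-{[(2R)-but-3-yn-2-yl]oxy}-6-{[(1S,3R)-2,2-dimethyl-3-(prop-1-en-2-yl)cyclobutyl]methyl}-8,9-dimethyl-4-propyl-3,4,8,9-tetrahydro-2H,10H-pyrano[2,3-f]chromene-2,10-dione | CCC[C@H]1CC(=O)Oc2c1c(O[C@H](C)C#C)c(C[C@@H]3C[C@H](C(C)=C)C3(C)C)c4O[C@H](C)[C@H](C)C(=O)c24
F2 | step 9 | tert-butyl (2S,3R)-2-methyl-3-{[(4S)-2-oxo-4-propyl-5-(triisopropylsilyloxy)chroman-7-yl]oxy}butanoate | C[C@@H](Oc1cc(O[Si](C(C)C)(C(C)C)C(C)C)c2c(c1)OC(=O)C[C@@H]2CCC)[C@H](C)C(=O)OC(C)(C)C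
F3 | step 9 | (4S,8R,9S)-8,9-dimethyl-4-propyl-5-(triisopropylsilyloxy)-3,4,8,9-tetrahydro-2H,10H-pyrano[2,3-f]chromene-2,10-dione | CCC[C@H]1CC(=O)Oc2c1c(O[Si](C(C)C)(C(C)C)C(C)C)cc4O[C@H](C)[C@H](C)C(=O)c24
F4 | step 6 | (4R)-5,7-dimethoxy-4-[(1E)-prop-1-en-1-yl]chroman-2-one | C/C=C/[C@H]1CC(=O)Oc2cc(OC)cc(OC)c21
F5 | step 8 | (2S,3S)-3-hydroxy-2-methylbutanoic acid | C[C@H](O)[C@H](C)C(=O)O
F6 | step 8 | (3S,4S)-3,4-dimethyloxetan-2-one | C[C@@H]1OC(=O)[C@H]1C
A1 | alternative 1 | (3S)-3-[(2R,3S)-8-{[(1S,3R)-2,2-dimethyl-3-(prop-1-en-2-yl)cyclobutyl]methyl}-5,7-dihydroxy-2,3-dimethyl-4-oxochroman-6-yl]hexanoic acid | C=C(C)[C@H]1C[C@@H](Cc2c(O)c([C@@H](CCC)CC(=O)O)c(O)c3c2O[C@H](C)[C@H](C)C3=O)C1(C)C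
A2 | alternative 2 | (3S)-3-[(2R,3S)-5-hydroxy-2,3-dimethyl-8,8-bis(3-methylbut-2-en-1-yl)-4,7-dioxo-3,4,7,8-tetrahydro-2H-chromen-6-yl]hexanoic acid | CC(C)=CCC1(CC=C(C)C)C(=O)C([C@@H](CCC)CC(=O)O)=C(O)C2=C1O[C@H](C)[C@H](C)C2=O
A3 | alternative 3 | (3S)-3-[(2R,3S)-5,7-dihydroxy-2,3-dimethyl-8-(3-methylbut-2-en-1-yl)-4-oxochroman-6-yl]hexanoic acid | CC(C)=CCc1c(O)c([C@@H](CCC)CC(=O)O)c(O)c2c1O[C@H](C)[C@H](C)C2=O
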